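The 17-membered macrocycle is opened at the C(sp2)–C(sp3) bond between C4 of the para-phenylene ring B and the CH2 of the ethano bridge that leads to ring C. This aryl–CH2CH2–aryl unit is the anti-Markovnikov hydroboration/cross-coupling adduct of a ring C styrene and a ring B aryl bromide. One intramolecular B-alkyl Suzuki–Miyaura reaction therefore converts a fully assembled open-chain precursor (vinyl on ring C, bromine on ring B, the three phenols as methyl ethers) directly into the saturated macrocycle. The precursor is itself joined by the same reaction type, run intermolecularly with iodide-over-bromide selectivity. The target has no stereocentre.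

Key step: step 6

Remark on ring labels: ring A is the trioxygenated ring, ring B the para-phenylene ring, ring C the 3-hydroxy-2-aryloxyphenyl ring and ring D the ortho-phenylene ring.
Remark on assumptions: compounds 1, 2, 5 and 6 are taken as commercially available; the target as drawn has no stereogenic element, so no stereocontrol is needed.

Step 1
Reactants: 1 3-hydroxy-4,5-dimethoxybenzaldehyde; 2 (4-bromophenyl)boronic acid
Product: 3 3-(4-bromophenoxy)-4,5-dimethoxybenzaldehyde
Conditions: Cu(OAc)2 (20 mol %), pyridine, 4 Å MS, O2 (1 atm), CH2Cl2, rt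
Reagents that add atoms: none
Why: Chan–Lam oxidative O-arylation, in which the phenoxide and the aryl group of the boronic acid meet on copper and reductive elimination gives the ring A–O–ring B diaryl ether under conditions that leave the aldehyde and the C–Br bond untouched, dioxygen being the terminal oxidant.

Step 2
Reactants: 3 3-(4-bromophenoxy)-4,5-dimethoxybenzaldehyde
Product: 4 1-(4-bromophenoxy)-5-ethenyl-2,3-dimethoxybenzene
Conditions: Ph3PCH3Br, KOtBu, THF, 0 °C → rt
Reagents that add atoms: methyltriphenylphosphonium bromide, C[P+](c1ccccc1)(c1ccccc1)c1ccccc1.[Br-]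
Why: Wittig methylenation of a non-enolisable aryl aldehyde with the unstabilised ylide should give the ring A styrene cleanly, the aryl bromide and the ethers being inert to the ylide.

Step 3
Reactants: 5 2-fluoro-3-methoxybenzaldehyde; 6 2-iodophenol
Product: 7 2-(2-iodophenoxy)-3-methoxybenzaldehyde
Conditions: K2CO3, DMA, 130 °C
Reagents that add atoms: none
Why: Nucleophilic aromatic substitution (SNAr), in which the ortho-formyl group stabilises the Meisenheimer adduct at C2 of 5 and fluoride leaves, while the C–I bond of 6 is untouched because no transition metal is present.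

Step 4
Reactants: 7 2-(2-iodophenoxy)-3-methoxybenzaldehyde
Product: 8 1-ethenyl-2-(2-iodophenoxy)-3-methoxybenzene
Conditions: Ph3PCH3Br, KOtBu, THF, 0 °C → rt
Reagents that add atoms: methyltriphenylphosphonium bromide, C[P+](c1ccccc1)(c1ccccc1)c1ccccc1.[Br-]
Why: Wittig methylenation with an ylide made by KOtBu (no organolithium, hence no iodine–metal exchange) should turn the hindered, non-enolisable aldehyde into the ring C vinyl group.

Step 5
Reactants: 4 1-(4-bromophenoxy)-5-ethenyl-2,3-dimethoxybenzene; 8 1-ethenyl-2-(2-iodophenoxy)-3-methoxybenzene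
Product: 10 1-(4-bromophenoxy)-5-{2-[2-(2-ethenyl-6-methoxyphenoxy)phenyl]ethyl}-2,3-dimethoxybenzene, via B-alkyl-9-BBN borane 9 (not isolated)
Conditions: 4, 9-BBN (0.95 equiv based on 4), THF, 0 °C → rt; then 8, PdCl2(dppf) (5 mol %), AsPh3, Cs2CO3, DMF/THF/H2O, rt
Reagents that add atoms: none
Why: Intermolecular B-alkyl Suzuki–Miyaura coupling, in which 9-BBN hydroborates styrene 4 at its terminal carbon before 8 is added (no B–H is left for the vinyl group of 8) and zerovalent palladium at room temperature should insert into the C–I bond of 8 much faster than into the electron-rich C–Br bond of ring B, so that bromide and vinyl both survive for the key step.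

Step 6
Reactants: 10 1-(4-bromophenoxy)-5-{2-[2-(2-ethenyl-6-methoxyphenoxy)phenyl]ethyl}-2,3-dimethoxybenzene
Product: 12 tri-O-methyl ether of the target macrocycle, via B-alkyl-9-BBN borane 11 (not isolated)
Conditions: 9-BBN (1.1 equiv), THF, rt; aq. Cs2CO3; then syringe-pump addition to PdCl2(dppf) (15 mol %), AsPh3, Cs2CO3, DMF/THF/H2O, 65 °C, final concentration about 1 mM
Reagents that add atoms: none
Why: 9-BBN adds to the only alkene of 10, the ring C vinyl group, with boron on the terminal carbon, so borane 11 carries its primary CH2–B bond at the carbon that must bond to ring B; zerovalent palladium from PdCl2(dppf) then inserts into the C4–Br bond of ring B, the base-activated borane passes its primary alkyl group to divalent palladium, and reductive elimination forges the C(sp3)–C(sp2) bond. The closest known reaction type is the intramolecular B-alkyl Suzuki–Miyaura coupling, an established way to close macrocycles and cyclophanes. The one ring closed is the 17-membered macrocycle, formed as an end-to-end closure by reductive elimination from an 18-membered alkyl(aryl)palladium chelate, free of small-ring stereoelectronic constraints. No stereocentre is created. The step needs ring closure to outrun intermolecular coupling, which slow addition at high dilution should secure, helped by the fold that the ortho-linked diaryl ether of rings C and D and the meta-linked ring A impose on the chain. It also needs anti-Markovnikov hydroboration and suppression of beta-hydride elimination, which the bulk of 9-BBN and the wide bite angle of dppf should provide.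

Step 7
Reactants: 12 tri-O-methyl ether of the target macrocycle
Product: 13 target CNP0290892.0 (macrocyclic bis(bibenzyl) triol)
Conditions: BBr3 (excess), CH2Cl2, −78 °C → rt; then H2O, 0 °C
Reagents that add atoms: none
Why: Lewis-acid ether cleavage, in which BBr3 binds each methoxy oxygen and bromide removes the methyl group by SN2 attack, whereas the two diaryl ether linkages offer no sp3 carbon and should stay intact, and aqueous work-up releases the three phenols.

Compound list
1 | 3-hydroxy-4,5-dimethoxybenzaldehyde | O=Cc1cc(O)c(OC)c(OC)c1 | starting material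
2 | (4-bromophenyl)boronic acid | OB(O)c1ccc(Br)cc1 | starting material
3 | 3-(4-bromophenoxy)-4,5-dimethoxybenzaldehyde | O=Cc1cc(Oc2ccc(Br)cc2)c(OC)c(OC)c1 | intermediate
4 | 1-(4-bromophenoxy)-5-ethenyl-2,3-dimethoxybenzene | C=Cc1cc(Oc2ccc(Br)cc2)c(OC)c(OC)c1 | intermediate
5 | 2-fluoro-3-methoxybenzaldehyde | O=Cc1cccc(OC)c1F | starting material
6 | 2-iodophenol | Oc1ccccc1I | starting material
7 | 2-(2-iodophenoxy)-3-methoxybenzaldehyde | O=Cc1cccc(OC)c1Oc1ccccc1I | intermediate
8 | 1-ethenyl-2-(2-iodophenoxy)-3-methoxybenzene | C=Cc1cccc(OC)c1Oc1ccccc1I | intermediate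
9 | 9-{2-[3-(4-bromophenoxy)-4,5-dimethoxyphenyl]ethyl}-9-borabicyclo[3.3.1]nonane | COc1cc(CCB2C3CCCC2CCC3)cc(Oc2ccc(Br)cc2)c1OC | intermediate (not isolated)
10 | 1-(4-bromophenoxy)-5-{2-[2-(2-ethenyl-6-methoxyphenoxy)phenyl]ethyl}-2,3-dimethoxybenzene | COc1cc(CCc2ccccc2Oc2c(C=C)cccc2OC)cc(Oc2ccc(Br)cc2)c1OC | intermediate
11 | 9-{2-[2-(2-{2-[3-(4-bromophenoxy)-4,5-dimethoxyphenyl]ethyl}phenoxy)-3-methoxyphenyl]ethyl}-9-borabicyclo[3.3.1]nonane | COc1cc(CCc2ccccc2Oc2c(CCB3C4CCCC3CCC4)cccc2OC)cc(Oc2ccc(Br)cc2)c1OC | intermediate (not isolated)
12 | tri-O-methyl ether of the target: 17-membered macrocycle with ring A (1,2-dimethoxy-3-aryloxy, bridged at C5), ring B (para-phenylene), ring C (3-methoxy-2-aryloxy) and ring D (ortho-phenylene), joined by two diaryl ether oxygens and two CH2CH2 bridges | COc1cc2cc(c1OC)Oc1ccc(cc1)CCc1cccc(OC)c1Oc1ccccc1CC2 | intermediate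
13 | target CNP0290892.0: the same macrocycle with three free hydroxyl groups (two on ring A, one on ring C) | Oc1cc2cc(c1O)Oc1ccc(cc1)CCc1cccc(O)c1Oc1ccccc1CC2 | target

Total step count: 7
Longest linear sequence: 5 steps (steps 1, 2, 5, 6, 7; the branch through steps 3, 4, 5, 6, 7 is equally long)

Steps most likely to fail

Step 6 (key macrocyclization). Intermolecular coupling to oligomers, protodeboronation or beta-hydride elimination may outrun the slow ring-closing alkyl transfer if the para-bridged ring is strained in the transition state. The fallback sets out from 10 and comes back at 12. An intramolecular Mizoroki–Heck reaction (Pd(OAc)2, P(o-tol)3, Et3N, DMF, 100 °C, high dilution) joins the same two carbons, because the long-lived arylpalladium bromide on ring B simply waits for the tethered ring C vinyl group. It should give the macrocyclic E-stilbene, 12 with CH=CH in place of the ring B/ring C CH2CH2 bridge F1. Hydrogenation (H2, Pd/C, EtOAc, rt) then should give 12.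

Step 5 (intermolecular coupling). Loss of iodide-over-bromide discrimination would let palladium insert into the C–Br bond of 9 or 10 and give oligomers, and any residual B–H would hydroborate the vinyl group of 8. The fallback sets out from 1 and 7 and comes back at 10; it builds the ring A/ring D bridge before bromine and vinyl are present. Ohira–Bestmann homologation of 1 (dimethyl (1-diazo-2-oxopropyl)phosphonate, K2CO3, MeOH, rt) should give 5-ethynyl-2,3-dimethoxyphenol F2. Sonogashira coupling with 7 (PdCl2(PPh3)2, CuI, Et3N, THF, rt) should give 2-{2-[(3-hydroxy-4,5-dimethoxyphenyl)ethynyl]phenoxy}-3-methoxybenzaldehyde F3. Hydrogenation of the alkyne (H2, Pd/C, EtOAc, rt, stopped before the aldehyde is touched) should give 2-{2-[2-(3-hydroxy-4,5-dimethoxyphenyl)ethyl]phenoxy}-3-methoxybenzaldehyde F4. Chan–Lam arylation with 2 under the conditions of step 1 should give 2-(2-{2-[3-(4-bromophenoxy)-4,5-dimethoxyphenyl]ethyl}phenoxy)-3-methoxybenzaldehyde F5. Wittig methylenation as in step 4 then should give 10.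

Step 1 (Chan–Lam arylation). Aryl transfer to copper may be sluggish for the ortho-methoxy phenol, so that protodeboronation and homocoupling of the boronic acid consume 2. The fallback sets out from 1 and comes back at 3. A redox-neutral Ullmann-type coupling of 1 with 1-bromo-4-iodobenzene (CuI, N,N-dimethylglycine, Cs2CO3, dioxane, 90 °C) uses an aryl iodide electrophile in place of oxidative coupling and should react at iodine only, giving 3 directly; it makes no new compound (F0).

Further compounds
F1 | step 6 | macrocyclic E-stilbene: 12 with an E-CH=CH unit in place of the ring B/ring C CH2CH2 bridge | COc1cc2cc(c1OC)Oc1ccc(cc1)/C=C/c1cccc(OC)c1Oc1ccccc1CC2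
F2 | step 5 | 5-ethynyl-2,3-dimethoxyphenol | C#Cc1cc(O)c(OC)c(OC)c1
F3 | step 5 | 2-{2-[(3-hydroxy-4,5-dimethoxyphenyl)ethynyl]phenoxy}-3-methoxybenzaldehyde | O=Cc1cccc(OC)c1Oc1ccccc1C#Cc1cc(O)c(OC)c(OC)c1
F4 | step 5 | 2-{2-[2-(3-hydroxy-4,5-dimethoxyphenyl)ethyl]phenoxy}-3-methoxybenzaldehyde | O=Cc1cccc(OC)c1Oc1ccccc1CCc1cc(O)c(OC)c(OC)c1
F5 | step 5 | 2-(2-{2-[3-(4-bromophenoxy)-4,5-dimethoxyphenyl]ethyl}phenoxy)-3-methoxybenzaldehyde | O=Cc1cccc(OC)c1Oc1ccccc1CCc1cc(Oc2ccc(Br)cc2)c(OC)c(OC)c1
F0 | step 1 | none | none
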